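## Analysis of the target

Atoms are numbered as in ent-kaurane. Read along the SMILES they are C17=C16(C15O2H)-C13-C12-C11-C9-C8(-C14-C13)-C7(=O)-O-C20-C10-C1(=O)-C2-C3-O-C6-C5-C4(C18)(C19), so 21 (C20H26O6) is a 6,7:8,15-diseco-ent-kauranoid. Ring A (C1-C5, C10) is a cyclohexanone whose C3 and C5 are bridged by O-C6 (a 6-oxabicyclo[3.2.1]octane with the gem-dimethyl carbon C4 as one-atom bridge). Ring B (C7, O, C20, C10, C9, C8) is a δ-lactone, spiro to ring A at the quaternary C10 and cis-fused to the cyclohexane ring C (C8, C9, C11-C14), which carries the 2-substituted acrylic acid at C13. The six stereocentres are 3R, 5R, 8S, 9R, 10S and 13R: on ring C, C7 and C10 are cis and C16 is trans to both (C10 and C16 equatorial, C7 axial); on ring A, C6 and C20 are cis, C9 is trans-diaxial to C6 and 1,3-diaxial to one C4 methyl group, and C3 is tied to C5 by the bridge. The two sets (C3, C5, C10 and C8, C9, C13) meet only at the C9-C10 bond, so no ring relays information between them until ring B exists. The sensitive groups are the β-alkoxy ketone C1/C3 (retro-oxa-Michael), C8-H (α to the lactone carbonyl, epimerisable), the β-acyloxy ketone C1/C10/C20 (retro-aldol once the lactone is opened) and the acrylic acid (Michael acceptor, easily hydrogenated). The hard part is the C9-C10 bond, which joins a tertiary carbon to a quaternary one flanked by C5 and the C4 methyl groups. The feature used here is a hidden 1,4-diketone C1/C8 built from two enones joined α′ to α′: opening the C3-O bond shows ring A as a cyclohex-2-enone (C1=O, C2=C3) with C10 as its α′ carbon, and removing C7 as a carbonyl insertion and C16 as a Michael donor shows ring C as a second cyclohex-2-enone (C8=O, C14=C13) with C9 as its α′ carbon.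

## Retrosynthetic reasoning

**C16=C17.** The acrylic acid of 21 is cut at the methylene carbon C17 and traced through the Mannich base 20 to the malonic acid 19. This is preferred to oxidising an isopropenyl group for two reasons. A malonate carries no alkene through the hydrogenation that sets C8, and it turns C13-C16 into a Michael bond. The forward step must methylenate and decarboxylate without touching C2 or C8.

**C8-H, then both bonds of C7 (ring B).** 19 goes back to the unsaturated lactone 18, and 18 is cut at C7-C8 and C7-O to give the hydroxy enol triflate 17. C7 becomes a one-carbon carbonyl insertion and C8 a former ketone carbon. Ring B then closes late, on a centre that no longer has to be attacked by a bulky partner, and C8 is set last on a rigid tricycle. The forward hydrogenation must add to the face that already bears H9.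

**C3-O and C6.** The bridge of 17 and 16 is opened by a retro-oxa-Michael step to the hydroxy enone 15. Its C6 is traced through the aldehyde 14 to the vinyl group of 13. While the bridge is absent, ring A has no enolisable hydrogen at all (C10 quaternary, C2 vinylic), so all base and triflation chemistry on ring C is done before the bridge is closed. The vinyl group is a hydroxymethyl group that needs no protecting group.

**C13-C16.** The enol triflate 13 comes from the ketone 12, and 12 is cut at C13-C16 into the bis-enone 10 and dibenzyl malonate 11. A chiral catalyst sets C13. C9, which is α to the C8 ketone, then settles trans-diequatorial to C13 by equilibration. The ring A enone cannot compete because its β-carbon C3 is neopentyl.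

**C9-C10 (key).** 10 is a 1,4-diketone, a dissonant pattern that no polar enolate/acceptor pair can give. It is cut at its central bond into two α′-dienolates held on one silicon atom, the mixed bis(dienol) ether 9. The cut is made here because it is the only bond between the two halves, and because both halves become simple enones. The forward reaction is an oxidative coupling that must form the quaternary C10 on the face opposite to the C5 substituent.

**Si-O, C10-C20, C5-C6.** 9 is assembled from the lithium dienolate 8 of ketone 4 and the chlorosilane 7, which comes from cyclohex-2-en-1-one 5 through its dienolate 6. C20 must be on C10 before C9 arrives, because the last group to enter goes anti to C6, and that group has to be C9. 4 comes from 2 by hydroxymethylation (3) and silylation. 2 comes from the achiral dienone 1 by a desymmetrising conjugate vinylation that sets C5.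

## Alternatives that were turned down

**Alternative 1:** the textbook cut, C9-C10 as a Michael bond along the consonant path C1(=O)-C10-C9-C8-C7(=O). In the forward sense the lithium dienolate 8 would add to methyl (5R)-5-(prop-1-en-2-yl)cyclohex-1-ene-1-carboxylate A1 to give the adduct A2, followed by desilylation and lactonisation.
- A tetrasubstituted, neopentyl-flanked enolate would have to attack the β-carbon of a weakly electrophilic, β-substituted cyclic enoate. The addition is reversible, and the temperature it needs would let 8 lose silanolate.
- Stereoelectronically preferred axial attack on the half-chair of A1 (C13 substituent equatorial) puts C10 cis to C16. This is the wrong 1,4-relation, and C9 of A2 cannot be epimerised.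
- A1 has the 1,3 ("meta") substitution pattern, which the p-menthane chiral pool does not offer, so it needs a synthesis of its own.

**Alternative 2:** ring C by a Diels-Alder reaction, cutting C8-C14 and C9-C11. In the forward sense the spiro dihydropyranone A3 (C8=C9) would react with 2-methyl-3-methylidenepenta-1,4-diene A4 to give the cis-fused adduct A5.
- The cis fusion would come for free, but the regiochemistry is against the plan. The diene terminus next to the 2-substituent bonds to the β-carbon C9, so the side chain ends on C12 instead of C13.
- C9 of A3 is neopentyl, which makes a poor dienophile poorer.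
- C13 of A5 emerges sp2 and would have to be reduced selectively and stereoselectively next to the isopropenyl group.

**Alternative 3:** restore ring B as a carbocycle and cleave C6-C7 later (the biogenetic order). In the forward sense methyl 3,3-dimethyl-6-oxocyclohexa-1,4-diene-1-carboxylate A6 (dienophile C5=C10) and the silyloxydiene A7 (C6=C7(OSiMe3)-C8=C9) would give the tricycle A8, followed by enol ether transposition and ozonolysis.
- One step would form both C5-C6 and C9-C10, but suprafacial addition to the cyclic dienophile makes these two bonds cis on ring A, while 21 needs them trans.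
- C5 could be corrected only at the C6 aldehyde stage. There an axial formyl group between two quaternary carbons and two sp2 ring atoms has no clear thermodynamic bias.
- C20 arrives as an ester that would have to be reduced beside two ketones.
- A7 again needs the "meta" ring C, and the C6/C7 oxidation states come out reversed.

Key step: step 5

Assumption: the sense of induction of (R)-BINAP in step 1 and of the (R)-binaphthoxide catalyst in step 6 is taken from the parent enone 5. If it is reversed on these substrates, the other ligand enantiomer is used.

## Route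

**Step 1**
Reactants: 1 4,4-dimethylcyclohexa-2,5-dien-1-one
Product: 2 (5R)-4,4-dimethyl-5-vinylcyclohex-2-en-1-one
Conditions: K[CH2=CHBF3] (0.8 equiv), [Rh(cod)2]BF4 (3 mol %), (R)-BINAP (3.3 mol %), toluene/H2O 10:1, 100 °C
Reagents that add atoms: potassium vinyltrifluoroborate C=C[B-](F)(F)F.[K+]
Why: Hayashi-Miyaura-type asymmetric 1,4-addition with a monovalent rhodium catalyst; the two faces of each C=C of 1 are enantiotopic, so one addition desymmetrises the ring and sets C5. The vinyl group is a latent C6 hydroxymethyl group, and the excess of 1 suppresses a second addition.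

**Step 2**
Reactants: 2 (5R)-4,4-dimethyl-5-vinylcyclohex-2-en-1-one
Product: 4 (5S,6R)-6-{[(tert-butyldimethylsilyl)oxy]methyl}-4,4-dimethyl-5-vinylcyclohex-2-en-1-one, via hydroxymethyl ketone 3 (not isolated)
Conditions: LiN(iPr)2, THF, −78 °C; CH2O (gas); H2O; crude 3, TBSCl, imidazole, DMF, rt
Reagents that add atoms: formaldehyde C=O; tert-butyldimethylsilyl chloride CC(C)(C)[Si](C)(C)Cl
Why: Kinetic α′-deprotonation (C10 is the only acidic site) and aldol addition, expected anti to the vinyl group; this C10 configuration is erased in step 4 and does not matter. Silylation blocks retro-aldol cleavage and dehydration.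

**Step 3**
Reactants: 5 cyclohex-2-en-1-one
Product: 7 chloro(cyclohexa-1,5-dien-1-yloxy)di(propan-2-yl)silane, via lithium dienolate 6 (not isolated)
Conditions: LiN(iPr)2, THF, −78 °C; iPr2SiCl2 (5 equiv), −78 °C to rt; distillation
Reagents that add atoms: dichlorodiisopropylsilane CC(C)[Si](Cl)(Cl)C(C)C
Why: The kinetic cross-conjugated dienolate is silylated on oxygen; the large excess of the hindered dichlorosilane stops the reaction at monosubstitution and is removed by distillation.

**Step 4**
Reactants: 4 (5S,6R)-6-{[(tert-butyldimethylsilyl)oxy]methyl}-4,4-dimethyl-5-vinylcyclohex-2-en-1-one; 7 chloro(cyclohexa-1,5-dien-1-yloxy)di(propan-2-yl)silane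
Product: 9 mixed diisopropylsilyl bis(dienol) ether of 4 and 5 (ring A: C1(O)=C10 and C2=C3; ring C: C8(O)=C9 and C13=C14), via lithium dienolate 8 (not isolated)
Conditions: LiN(iPr)2, THF, −78 °C; 7, −78 °C to 0 °C; filtration, used crude
Reagents that add atoms: none
Why: C10-H is the only enolisable position of 4, and the hard chlorosilane reacts at the enolate oxygen (stepwise synthesis of an unsymmetrical silyl bis-enol ether). At −78 °C loss of silanolate from 8 should be slow.

**Step 5**
Reactants: 9 mixed diisopropylsilyl bis(dienol) ether
Product: 10 α′,α′-linked bis-enone 6-{[(tert-butyldimethylsilyl)oxy]methyl}-4,4-dimethyl-6-(2-oxocyclohex-3-en-1-yl)-5-vinylcyclohex-2-en-1-one (C9-C10 bond trans to the vinyl group; C5 and C10 spatially as in 21; C9 labile and drawn as in 21)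
Conditions: (NH4)2Ce(NO3)6 (2.2 equiv), NaHCO3 (4.5 equiv), MeCN, −10 °C
Reagents that add atoms: none
Why: Tetravalent cerium removes one electron from the more electron-rich, tetrasubstituted dienol ether of ring A, which puts radical character on C10; C10 attacks C9, the nucleophilic terminus of the ring C dienol ether held close by the O-Si-O tether, and a second one-electron oxidation with loss of the silicon group frees both carbonyl groups, so that the enones C1(=O)-C2=C3 and C8(=O)-C14=C13 come out intact. The closest known reaction type is the oxidative cross-coupling of unsymmetrical silyl bis-enol ethers with (NH4)2Ce(NO3)6, which is established for pairs of cyclic ketones and for quaternary α-carbons. No ring of 21 is closed; the only ring formed is a transient seven-membered 1,3-dioxa-2-silacycle (C10, C1, O, Si, O, C8, C9), closed 7-endo-trig because attack at C9 leaves an oxygen-stabilised allyl radical at C8, while 6-exo attack at C8 would leave an unstabilised one. C10 is controlled by C5: in the flat cyclohexadiene ring of 9 the vinyl group stands pseudoaxial to escape the C4 methyl groups and the C10 side chain, the new bond forms on the opposite face, and C20 is pushed to the side of C6, which is the trans-diaxial C9/C6 relation of 21. C9 is formed without control, but it stays α to the C8 ketone and is set by equilibration in step 6. The step needs cross- over homo-coupling (secured by the tether), C9 over C13 as the reacting terminus of ring C (ring size and radical stability) and survival of the vinyl group and the silyl ether (both should be inert to the buffered oxidant at low temperature). In one operation it makes the most hindered bond of 21, its quaternary centre and the 1,4-diketone that later accepts C7 and C16, from two enones that are joined only through oxygen.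

**Step 6**
Reactants: 10 α′,α′-linked bis-enone; 11 dibenzyl malonate
Product: 12 dibenzyl 2-[(13R)-8-oxo-9-(ring A)cyclohexyl]malonate (target numbering; malonate on C13 trans to C10 on C9, both equatorial)
Conditions: 11 (1.2 equiv), LiAl[(R)-binaphthoxide]2 (10 mol %, from LiAlH4 and (R)-BINOL), THF, rt; then DBU (20 mol %), CH2Cl2, rt
Reagents that add atoms: none
Why: Catalytic asymmetric Michael addition with a Lewis acid/Brønsted base binaphthoxide, a reaction type optimised on cyclohex-2-enones; C13 is set by the catalyst, and the ring A enone is inert because C3 is neopentyl. DBU then equilibrates C9 to the diequatorial trans-2,5-disubstituted cyclohexanone, which is the C9/C13 relation of 21.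

**Step 7**
Reactants: 12 Michael adduct
Product: 13 enol triflate C8(OTf)=C14 of 12
Conditions: Tf2O, 2,6-di-tert-butyl-4-methylpyridine, CH2Cl2, 0 °C to rt
Reagents that add atoms: trifluoromethanesulfonic anhydride O=S(=O)(OS(=O)(=O)C(F)(F)F)C(F)(F)F
Why: O-Triflylation of the only enolisable ketone followed by loss of the accessible C14 proton; C9-H is shielded by C10, and a C8=C9 alkene would be tetrasubstituted next to a quaternary carbon. The non-basic conditions leave the malonate and C9 untouched.

**Step 8**
Reactants: 13 enol triflate
Product: 16 bridged ether (6-oxabicyclo[3.2.1]octanone ring A with C3-O-C6 closed; enol triflate malonate and silyl ether retained), via aldehyde 14 (not isolated), via hydroxy enone 15 (not isolated)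
Conditions: O3, CH2Cl2, −78 °C; Me2S; volatiles removed; NaBH(OAc)3, AcOH, CH2Cl2, 0 °C; then DBU (20 mol %), CH2Cl2, rt
Reagents that add atoms: ozone [O-][O+]=O
Why: The monosubstituted alkene is by far the most electron-rich π bond (the others are an enone and an enol triflate); the aldehyde is reduced at once by the mild acyloxyborohydride, so that C5 has no chance to epimerise and the ketone survives. The C6 hydroxyl group then adds to C3 in a 5-exo-trig oxa-Michael reaction, and because it reaches only its own face of the ring, C3 follows from C5.

**Step 9**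
Reactants: 16 bridged ether
Product: 17 hydroxy enol triflate (free C20 hydroxymethyl group)
Conditions: HF·pyridine, THF, 0 °C to rt
Reagents that add atoms: none
Why: Desilylation under acidic conditions avoids the alkoxide that would start a retro-aldol loss of C20; enol triflate, bridge and benzyl esters are stable.

**Step 10**
Reactants: 17 hydroxy enol triflate
Product: 18 unsaturated spiro lactone (ring B closed; C8=C14)
Conditions: CO (1 atm), Pd(PPh3)4 (10 mol %), iPr2NEt, DMF, 60 °C
Reagents that add atoms: carbon monoxide [C-]#[O+]
Why: Carbonylative lactonisation: oxidative addition of zerovalent palladium into the C8-O bond, CO insertion, and capture of the acyl-palladium species by the C20 hydroxyl group close the six-membered lactone and bring in C7.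

**Step 11**
Reactants: 18 unsaturated spiro lactone
Product: 19 saturated cis-fused lactone malonic acid
Conditions: H2 (1 atm), Pd/C, EtOAc/EtOH, rt
Reagents that add atoms: none
Why: Heterogeneous syn-hydrogenation of C8=C14; in 18, H9 is axial on ring B and the C1 carbonyl group is axial on the opposite face, 1,3 to C8, so hydrogen should add on the side of H9 and give the cis fusion (8S). The same conditions cleave both benzyl esters.

**Step 12**
Reactants: 19 saturated cis-fused lactone malonic acid
Product: 21 target CNP0268721.2, via Mannich base 20 (not isolated)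
Conditions: aq CH2O, Et2NH, EtOAc, 0 °C to reflux
Reagents that add atoms: formaldehyde C=O
Why: Mannich reaction of the monosubstituted malonic acid followed by decarboxylative elimination of the amine, the classical route to 2-substituted acrylic acids. The malonic acid is far more reactive than C2 of the ketone, and the weak base should leave C8 alone.

## Compound list

1 | 4,4-dimethylcyclohexa-2,5-dien-1-one | CC1(C)C=CC(=O)C=C1 | starting material
2 | (5R)-4,4-dimethyl-5-vinylcyclohex-2-en-1-one | C=C[C@H]1CC(=O)C=CC1(C)C | intermediate
3 | (5S,6R)-6-(hydroxymethyl)-4,4-dimethyl-5-vinylcyclohex-2-en-1-one | C=C[C@H]1[C@H](CO)C(=O)C=CC1(C)C | intermediate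
4 | (5S,6R)-6-{[(tert-butyldimethylsilyl)oxy]methyl}-4,4-dimethyl-5-vinylcyclohex-2-en-1-one | C=C[C@H]1[C@H](CO[Si](C)(C)C(C)(C)C)C(=O)C=CC1(C)C | intermediate
5 | cyclohex-2-en-1-one | O=C1C=CCCC1 | starting material
6 | lithium cyclohexa-1,5-dien-1-olate | [Li+].[O-]C1=CCCC=C1 | intermediate
7 | chloro(cyclohexa-1,5-dien-1-yloxy)di(propan-2-yl)silane | CC(C)[Si](Cl)(OC1=CCCC=C1)C(C)C | intermediate
8 | lithium dienolate of 4 | [Li+].[O-]C1=C(CO[Si](C)(C)C(C)(C)C)[C@H](C=C)C(C)(C)C=C1 | intermediate
9 | mixed diisopropylsilyl bis(dienol) ether of 4 and 5 | C=C[C@H]1C(CO[Si](C)(C)C(C)(C)C)=C(O[Si](C(C)C)(C(C)C)OC2=CCCC=C2)C=CC1(C)C | intermediate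
10 | α′,α′-linked bis-enone | O=C1C=CCC[C@H]1[C@]1(CO[Si](C)(C)C(C)(C)C)C(=O)C=CC(C)(C)[C@H]1C=C | intermediate
11 | dibenzyl malonate | O=C(CC(=O)OCc1ccccc1)OCc1ccccc1 | starting material
12 | Michael adduct (C8 ketone, malonate on C13) | O=C(OCc1ccccc1)C(C(=O)OCc1ccccc1)[C@@H]1CC[C@H](C(=O)C1)[C@]1(CO[Si](C)(C)C(C)(C)C)C(=O)C=CC(C)(C)[C@H]1C=C | intermediate
13 | enol triflate C8(OTf)=C14 | O=C(OCc1ccccc1)C(C(=O)OCc1ccccc1)[C@@H]1CC[C@H](C(OS(=O)(=O)C(F)(F)F)=C1)[C@]1(CO[Si](C)(C)C(C)(C)C)C(=O)C=CC(C)(C)[C@H]1C=C | intermediate
14 | C6 aldehyde | O=C(OCc1ccccc1)C(C(=O)OCc1ccccc1)[C@@H]1CC[C@H](C(OS(=O)(=O)C(F)(F)F)=C1)[C@]1(CO[Si](C)(C)C(C)(C)C)C(=O)C=CC(C)(C)[C@H]1C=O | intermediate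
15 | C6 hydroxy enone | O=C(OCc1ccccc1)C(C(=O)OCc1ccccc1)[C@@H]1CC[C@H](C(OS(=O)(=O)C(F)(F)F)=C1)[C@]1(CO[Si](C)(C)C(C)(C)C)C(=O)C=CC(C)(C)[C@H]1CO | intermediate
16 | bridged ether (C3-O-C6 closed) | O=C(OCc1ccccc1)C(C(=O)OCc1ccccc1)[C@@H]1CC[C@H](C(OS(=O)(=O)C(F)(F)F)=C1)[C@]1(CO[Si](C)(C)C(C)(C)C)C(=O)C[C@H]2OC[C@@H]1C2(C)C | intermediate
17 | hydroxy enol triflate | O=C(OCc1ccccc1)C(C(=O)OCc1ccccc1)[C@@H]1CC[C@H](C(OS(=O)(=O)C(F)(F)F)=C1)[C@]1(CO)C(=O)C[C@H]2OC[C@@H]1C2(C)C | intermediate
18 | unsaturated spiro lactone (C8=C14) | O=C(OCc1ccccc1)C(C(=O)OCc1ccccc1)[C@@H]1CC[C@@H]2C(=C1)C(=O)OC[C@]21C(=O)C[C@H]2OC[C@@H]1C2(C)C | intermediate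
19 | saturated cis-fused lactone malonic acid | OC(=O)C(C(=O)O)[C@@H]1CC[C@@H]2[C@H](C1)C(=O)OC[C@]21C(=O)C[C@H]2OC[C@@H]1C2(C)C | intermediate
20 | 2-(diethylaminomethyl)malonic acid (Mannich base of 19) | CCN(CC)CC(C(=O)O)(C(=O)O)[C@@H]1CC[C@@H]2[C@H](C1)C(=O)OC[C@]21C(=O)C[C@H]2OC[C@@H]1C2(C)C | intermediate
21 | CNP0268721.2, (3R,5R,8S,9R,10S,13R) | C=C(C(=O)O)[C@@H]1CC[C@@H]2[C@H](C1)C(=O)OC[C@]21C(=O)C[C@H]2OC[C@@H]1C2(C)C | target

## Step count and least certain steps

Total step count: 12. Longest linear sequence: 11 (steps 1, 2 and 4 to 12; step 3 is a one-step branch).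

**Step 5 (key step).**
- What may go wrong: bond formation at the congested C10 may be slower than decay of the radical cation. That decay is desilylation back to the two ketones, or dehydrogenation of the ring C dienol ether to an aryl silyl ether. Facial selectivity may also be eroded, because the face anti to the vinyl group carries a pseudoaxial C4 methyl group.
- Fallback: a polar umpolung in place of an oxidation. It sets out from 4.
  - The dienolate 8 is added to the nitrosoalkene released in situ from 2-chlorocyclohexan-1-one oxime F1 (made from commercial 2-chlorocyclohexanone and hydroxylamine). This small and very reactive acceptor gives the α-substituted oxime F2.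
  - Reductive deoximation with aqueous TiCl3/NH4OAc (trivalent titanium) gives the saturated 1,4-diketone F3.
  - Dehydrogenation with IBX on the only accessible α-methylene group (C14) comes back to the route at 10.

**Step 4.**
- What may go wrong: deprotonation of the hindered tertiary C10-H may be incomplete, and the lithium enolate may lose silanolate before it is trapped.
- Fallback: no metal enolate at all. It sets out from 4.
  - Soft enolisation with Me3SiOTf/Et3N gives the trimethylsilyl dienol ether F4.
  - N-Bromosuccinimide gives the tertiary α-bromo enone F5.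
  - Irradiation with visible light in the presence of Ir(ppy)3 and 2,6-lutidine generates the C10 radical. This adds to C9 of commercial 2-(trimethylsilyloxy)cyclohexa-1,3-diene F6.
  - Oxidation and desilylation of the adduct radical give 10, so the fallback bypasses steps 4 and 5.

**Step 1.**
- What may go wrong: insertion at the neopentyl β-carbon may be slow, a second addition may compete, and enantioselectivity may be eroded at the temperature required.
- Fallback: iminium activation with a different one-carbon donor. It sets out from 1.
  - Nitromethane with 9-amino-9-deoxy-epi-quinidine or 9-amino-9-deoxy-epi-quinine (whichever pseudoenantiomer furnishes the (5S)-adduct) and benzoic acid gives (5S)-4,4-dimethyl-5-(nitromethyl)cyclohex-2-en-1-one F7.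
  - A Nef reaction (NaOMe, then aqueous TiCl3/NH4OAc) gives (1S)-2,2-dimethyl-5-oxocyclohex-3-ene-1-carbaldehyde F8.
  - Non-basic methylenation of the aldehyde (Zn, CH2Br2, TiCl4) comes back at 2.

**Step 6.**
- What may go wrong: the catalyst may bind poorly to an enone with a very large α′ substituent. Catalyst control may be eroded by the resident stereocentres, and the 1,4-diketone may close by aldol reaction (C14 onto C1).
- Fallback: C13 is set first, on the parent substrate. It sets out from 5 and 11.
  - The same catalyst gives dibenzyl 2-[(1R)-3-oxocyclohexyl]malonate F9.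
  - The dienolate 8 (from 4) is silylated with excess iPr2SiCl2 to the chlorosilane F10.
  - F9 is deprotonated with two equivalents of LiN(iPr)2. The malonate anion shields C14, so the ketone should enolise towards C9. This dianion is added to F10 to give the mixed bis-enol ether F11.
  - Oxidation as in step 5 comes back at 12.

**Step 11.**
- What may go wrong: the alkene may migrate to the tetrasubstituted C8=C9 position on the metal surface, or hydrogen may add from the wrong face and give the trans-fused lactone.
- Fallback: C8 is set by protonation and equilibration instead of syn-addition. It sets out from 18.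
  - Conjugate reduction with [(Ph3P)CuH]6 gives the saturated dibenzyl ester F12.
  - Its only acidic stereocentre, C8, is equilibrated with DBU. The cis-lactone keeps C11 anti to the bulky C5, while the trans isomer forces C11 gauche to C5.
  - Hydrogenolysis (H2, Pd/C) comes back at 19.

## Further compounds

F1 | step 5 | 2-chlorocyclohexan-1-one oxime (racemic) | ON=C1CCCCC1Cl
F2 | step 5 | α-substituted cyclohexanone oxime (C9-C10 formed) | ON=C1CCCC[C@H]1[C@]1(CO[Si](C)(C)C(C)(C)C)C(=O)C=CC(C)(C)[C@H]1C=C
F3 | step 5 | saturated 1,4-diketone | O=C1CCCC[C@H]1[C@]1(CO[Si](C)(C)C(C)(C)C)C(=O)C=CC(C)(C)[C@H]1C=C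
F4 | step 4 | trimethylsilyl dienol ether of 4 | C=C[C@H]1C(CO[Si](C)(C)C(C)(C)C)=C(O[Si](C)(C)C)C=CC1(C)C
F5 | step 4 | tertiary α-bromo enone (Br anti to vinyl) | C=C[C@H]1[C@@](Br)(CO[Si](C)(C)C(C)(C)C)C(=O)C=CC1(C)C
F6 | step 4 | 2-(trimethylsilyloxy)cyclohexa-1,3-diene | C[Si](C)(C)OC1=CCCC=C1
F7 | step 1 | (5S)-4,4-dimethyl-5-(nitromethyl)cyclohex-2-en-1-one | O=C1C=CC(C)(C)[C@H](C1)C[N+](=O)[O-]
F8 | step 1 | (1S)-2,2-dimethyl-5-oxocyclohex-3-ene-1-carbaldehyde | O=C[C@H]1CC(=O)C=CC1(C)C
F9 | step 6 | dibenzyl 2-[(1R)-3-oxocyclohexyl]malonate | O=C1CCC[C@H](C1)C(C(=O)OCc1ccccc1)C(=O)OCc1ccccc1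
F10 | step 6 | chloro(diisopropyl)silyl dienol ether of 4 | C=C[C@H]1C(CO[Si](C)(C)C(C)(C)C)=C(O[Si](Cl)(C(C)C)C(C)C)C=CC1(C)C
F11 | step 6 | mixed diisopropylsilyl bis-enol ether of 4 and F9 | C=C[C@H]1C(CO[Si](C)(C)C(C)(C)C)=C(O[Si](C(C)C)(C(C)C)OC2=CCC[C@H](C2)C(C(=O)OCc2ccccc2)C(=O)OCc2ccccc2)C=CC1(C)C
F12 | step 11 | saturated cis-fused lactone dibenzyl malonate | O=C(OCc1ccccc1)C(C(=O)OCc1ccccc1)[C@@H]1CC[C@@H]2[C@H](C1)C(=O)OC[C@]21C(=O)C[C@H]2OC[C@@H]1C2(C)C
A1 | alternative 1 | methyl (5R)-5-(prop-1-en-2-yl)cyclohex-1-ene-1-carboxylate | COC(=O)C1=CCC[C@H](C1)C(C)=C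
A2 | alternative 1 | Michael adduct with the configuration that would be needed | COC(=O)[C@H]1C[C@H](C(C)=C)CC[C@H]1[C@]1(CO[Si](C)(C)C(C)(C)C)C(=O)C=CC(C)(C)[C@H]1C=C
A3 | alternative 2 | spiro dihydropyranone (C8=C9) on the bridged ring A | O=C1C=C[C@]2(CO1)C(=O)C[C@H]1OC[C@@H]2C1(C)C
A4 | alternative 2 | 2-methyl-3-methylidenepenta-1,4-diene | C=CC(=C)C(C)=C
A5 | alternative 2 | cis-fused cycloadduct with the regiochemistry that would be needed (C12=C13) | CC(=C)C1=CC[C@@H]2[C@H](C1)C(=O)OC[C@]21C(=O)C[C@H]2OC[C@@H]1C2(C)C
A6 | alternative 3 | methyl 3,3-dimethyl-6-oxocyclohexa-1,4-diene-1-carboxylate | COC(=O)C1=CC(C)(C)C=CC1=O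
A7 | alternative 3 | trimethyl({1-[(5R)-5-(prop-1-en-2-yl)cyclohex-1-en-1-yl]vinyl}oxy)silane | C=C(O[Si](C)(C)C)C1=CCC[C@H](C1)C(C)=C
A8 | alternative 3 | cis-fused tricyclic cycloadduct (C5-C6 and C9-C10 cis on ring A) | COC(=O)[C@@]12C(=O)C=CC(C)(C)[C@@H]1CC(O[Si](C)(C)C)=C1C[C@H](C(C)=C)CC[C@H]12
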